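**Retrosynthetic overview**

1. Target 21 comes from the protected flavanone 19 by desilylation and hydrogenolysis; the three arenes are bought and no aromatic ring is built.
2. Ring C (O1–C2–C3–C4(=O)–C4a–C8a) is cut at C4–C4a and O1–C8a. The feature that allows this: C4 (acyl) and O1 (ether) sit on the ortho carbons C4a and C8a of ring A, and O1–C2–C3–C4 is a β-oxy acyl unit. This leaves the four-membered lactone O1–C2–C3–C4, with C2 already set, and a ring A aryllithium that carries C–Li at C4a and C–F at C8a.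
3. The oxetan-2-one comes from aldehyde 12 by a catalytic asymmetric ketene–aldehyde [2+2]; the aldehyde comes from aryl bromide 10.
4. The threo side chain is set first by an Evans syn aldol of an aryloxyacetyl imide with 4-(benzyloxy)benzaldehyde.
5. Ring order: oxetanone (step 7), then ring C by four- to six-membered ring expansion (step 10).

Key step: step 10

Assumption: O-trimethylsilylquinidine is taken as the pseudoenantiomer that delivers the (S)-lactone in step 7; if a trial on 3,4,5-trimethoxybenzaldehyde shows the opposite sense, O-trimethylsilylquinine replaces it and nothing else changes.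

**Route**

Step 1
Reactants: 1 (S)-4-benzyloxazolidin-2-one; 2 bromoacetyl bromide
Product: 3 (S)-4-benzyl-3-(2-bromoacetyl)oxazolidin-2-one
Conditions: n-BuLi, THF, −78 °C; then 2, −78 → 0 °C
Reagents that add atoms: none
Why: N-acylation of the lithiated oxazolidinone by the acid bromide is much faster at −78 °C than displacement of the α-bromide.

Step 2
Reactants: 3 (S)-4-benzyl-3-(2-bromoacetyl)oxazolidin-2-one; 4 4-bromo-2,6-dimethoxyphenol
Product: 5 (S)-4-benzyl-3-[2-(4-bromo-2,6-dimethoxyphenoxy)acetyl]oxazolidin-2-one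
Conditions: K2CO3, acetone, rt
Reagents that add atoms: none
Why: Williamson etherification, in which the acidic phenol is deprotonated by carbonate and displaces the activated α-bromide by SN2 without attacking the imide carbonyls.

Step 3
Reactants: 5 (S)-4-benzyl-3-[2-(4-bromo-2,6-dimethoxyphenoxy)acetyl]oxazolidin-2-one; 6 4-(benzyloxy)benzaldehyde
Product: 8 (S)-4-benzyl-3-[(2S,3R)-3-[4-(benzyloxy)phenyl]-2-(4-bromo-2,6-dimethoxyphenoxy)-3-hydroxypropanoyl]oxazolidin-2-one, via Z-dibutylboron enolate 7 (not isolated)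
Conditions: Bu2BOTf, iPr2NEt, CH2Cl2, 0 °C; 6, −78 → 0 °C; pH 7 buffer, MeOH, H2O2
Reagents that add atoms: none
Why: Evans syn glycolate aldol, in which the Z-boron enolate reacts through a closed Zimmerman–Traxler chair and the (S)-benzyl group of the auxiliary shields one enolate face, so both side-chain stereocentres are set together as the threo (syn) pair with the absolute sense fixed by the auxiliary.

Step 4
Reactants: 8 (S)-4-benzyl-3-[(2S,3R)-3-[4-(benzyloxy)phenyl]-2-(4-bromo-2,6-dimethoxyphenoxy)-3-hydroxypropanoyl]oxazolidin-2-one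
Product: 9 (1R,2R)-1-[4-(benzyloxy)phenyl]-2-(4-bromo-2,6-dimethoxyphenoxy)propane-1,3-diol
Conditions: NaBH4, THF/H2O, 0 °C → rt
Reagents that add atoms: none
Why: Reductive removal of the auxiliary, in which borohydride reduces the activated exocyclic imide carbonyl to the primary alcohol and leaves the aryl bromide, the benzyl ether and both stereocentres untouched.

Step 5
Reactants: 9 (1R,2R)-1-[4-(benzyloxy)phenyl]-2-(4-bromo-2,6-dimethoxyphenoxy)propane-1,3-diol
Product: 10 2-{[(1R,2R)-1-[4-(benzyloxy)phenyl]-1,3-bis(tert-butyldimethylsilyloxy)propan-2-yl]oxy}-5-bromo-1,3-dimethoxybenzene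
Conditions: TBSOTf, 2,6-lutidine, CH2Cl2, −78 → 0 °C
Reagents that add atoms: tert-butyldimethylsilyl triflate, CC(C)(C)[Si](C)(C)OS(=O)(=O)C(F)(F)F
Why: Silyl ether formation with the silyl triflate, which is reactive enough to cap the hindered secondary benzylic alcohol as well as the primary one under buffered conditions.

Step 6
Reactants: 10 2-{[(1R,2R)-1-[4-(benzyloxy)phenyl]-1,3-bis(tert-butyldimethylsilyloxy)propan-2-yl]oxy}-5-bromo-1,3-dimethoxybenzene
Product: 12 4-{[(1R,2R)-1-[4-(benzyloxy)phenyl]-1,3-bis(tert-butyldimethylsilyloxy)propan-2-yl]oxy}-3,5-dimethoxybenzaldehyde, via aryllithium 11 (not isolated)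
Conditions: n-BuLi, THF, −78 °C; DMF, −78 → 0 °C; H2O
Reagents that add atoms: N,N-dimethylformamide, CN(C)C=O
Why: Bromine–lithium exchange, faster at −78 °C than any deprotonation, followed by Bouveault formylation of the aryllithium with DMF.

Step 7
Reactants: 12 4-{[(1R,2R)-1-[4-(benzyloxy)phenyl]-1,3-bis(tert-butyldimethylsilyloxy)propan-2-yl]oxy}-3,5-dimethoxybenzaldehyde
Product: 13 (S)-4-(4-{[(1R,2R)-1-[4-(benzyloxy)phenyl]-1,3-bis(tert-butyldimethylsilyloxy)propan-2-yl]oxy}-3,5-dimethoxyphenyl)oxetan-2-one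
Conditions: AcCl (slow addition), iPr2NEt, O-trimethylsilylquinidine (10 mol %), LiClO4, CH2Cl2/Et2O, −78 → −40 °C
Reagents that add atoms: acetyl chloride, CC(Cl)=O
Why: Catalytic asymmetric ketene–aldehyde [2+2] (acyl halide–aldehyde cyclocondensation), in which ketene formed in the flask gives a chiral ammonium enolate with the alkaloid that attacks one face of the LiClO4-activated aldehyde and lactonises, so the future C2 is set as S under catalyst control, far from the side-chain stereocentres.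

Step 8
Reactants: 14 5-fluorobenzene-1,3-diol
Product: 15 1,3-bis(benzyloxy)-5-fluorobenzene
Conditions: BnBr, K2CO3, DMF, rt → 50 °C
Reagents that add atoms: benzyl bromide, BrCc1ccccc1
Why: Double Williamson benzylation of the two phenols.

Step 9
Reactants: 15 1,3-bis(benzyloxy)-5-fluorobenzene
Product: 16 1,5-bis(benzyloxy)-2-bromo-3-fluorobenzene
Conditions: NBS, MeCN, 0 °C → rt, dark
Reagents that add atoms: N-bromosuccinimide, O=C1CCC(=O)N1Br
Why: Electrophilic aromatic bromination, expected at the position ortho to one benzyloxy group and para to the other (next to fluorine), which is less hindered than the position between the two benzyloxy groups.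

Step 10
Reactants: 16 1,5-bis(benzyloxy)-2-bromo-3-fluorobenzene; 13 (S)-4-(4-{[(1R,2R)-1-[4-(benzyloxy)phenyl]-1,3-bis(tert-butyldimethylsilyloxy)propan-2-yl]oxy}-3,5-dimethoxyphenyl)oxetan-2-one
Product: 19 (2S)-5,7-bis(benzyloxy)-2-(4-{[(1R,2R)-1-[4-(benzyloxy)phenyl]-1,3-bis(tert-butyldimethylsilyloxy)propan-2-yl]oxy}-3,5-dimethoxyphenyl)chroman-4-one, via aryllithium 17 (not isolated), via lithium keto-alkoxide 18 (not isolated)
Conditions: 16, n-BuLi (0.98 equiv to 13), THF, −78 °C; transfer cold into 13, THF, −78 °C; DMPU, −78 → 0 °C; aq. NH4Cl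
Reagents that add atoms: none
Why: Proposed new method: aryllithium 17, made by bromine–lithium exchange and kept below −70 °C so that it does not lose LiF, adds to the strained lactone carbonyl C4 of 13; the tetrahedral oxetane alkoxide collapses with cleavage of the acyl C4–O1 bond, and the lithium alkoxide 18 then displaces the fluoride on C8a, now ortho to the new aryl ketone, by intramolecular SNAr through a Meisenheimer complex with LiF as the sink. The closest known reaction types are the acyl–oxygen opening of β-lactones by organolithium reagents to β-hydroxy ketones, the alkoxide SNAr closure of 2-fluoroaryl β-hydroxyalkyl ketones to chroman-4-ones, and the insertion of arynes into acyl–heteroatom σ bonds, which this stepwise sequence imitates without a free aryne. Ring C is closed at O1–C8a by a 6-exo addition–elimination on the arene; O1, C2, C3 and C4 are the four ring atoms of the oxetanone and C4a and C8a are inserted into its C4–O1 bond, a four- to six-membered ring expansion. No stereocentre is created: C2 is C4 of the lactone, none of its four bonds is broken, and the S configuration from step 7 is carried over with retention. The step needs carbonyl attack in preference to deprotonation at C3 or SN2 attack at C2 (a hard aryllithium at −78 °C), a single addition (the new ketone is flanked by F and OBn, and 17 is added to 13 and never in excess), and ring closure faster than retro-aldol cleavage of 18 (intramolecularity, DMPU and the Li–F affinity), with no base left at the end that could open the flavanone at C2.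

Step 11
Reactants: 19 (2S)-5,7-bis(benzyloxy)-2-(4-{[(1R,2R)-1-[4-(benzyloxy)phenyl]-1,3-bis(tert-butyldimethylsilyloxy)propan-2-yl]oxy}-3,5-dimethoxyphenyl)chroman-4-one
Product: 20 (2S)-5,7-bis(benzyloxy)-2-(4-{[(1R,2R)-1-[4-(benzyloxy)phenyl]-1,3-dihydroxypropan-2-yl]oxy}-3,5-dimethoxyphenyl)chroman-4-one
Conditions: HF·pyridine, pyridine, THF, 0 °C → rt
Reagents that add atoms: none
Why: Fluoride-mediated desilylation under buffered acidic conditions, which avoids the base-induced retro-oxa-Michael opening that would epimerise C2.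

Step 12
Reactants: 20 (2S)-5,7-bis(benzyloxy)-2-(4-{[(1R,2R)-1-[4-(benzyloxy)phenyl]-1,3-dihydroxypropan-2-yl]oxy}-3,5-dimethoxyphenyl)chroman-4-one
Product: 21 (2S)-5,7-dihydroxy-2-(4-{[(1R,2R)-1,3-dihydroxy-1-(4-hydroxyphenyl)propan-2-yl]oxy}-3,5-dimethoxyphenyl)chroman-4-one
Conditions: H2 (1 atm), Pd/C, EtOAc/MeOH, rt
Reagents that add atoms: none
Why: Catalytic hydrogenolysis of the three aryl benzyl ethers, which in neutral solvent at 1 atm should be faster than hydrogenolysis of the secondary benzylic alcohol or of the C2–O1 bond of ring C.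

**Compound list**

1 | (S)-4-benzyloxazolidin-2-one | O=C1N[C@@H](Cc2ccccc2)CO1 | starting material
2 | bromoacetyl bromide | BrCC(Br)=O | starting material
3 | (S)-4-benzyl-3-(2-bromoacetyl)oxazolidin-2-one | O=C(CBr)N1[C@@H](Cc2ccccc2)COC1=O | intermediate
4 | 4-bromo-2,6-dimethoxyphenol | COc1cc(Br)cc(OC)c1O | starting material
5 | (S)-4-benzyl-3-[2-(4-bromo-2,6-dimethoxyphenoxy)acetyl]oxazolidin-2-one | COc1cc(Br)cc(OC)c1OCC(=O)N1[C@@H](Cc2ccccc2)COC1=O | intermediate
6 | 4-(benzyloxy)benzaldehyde | O=Cc1ccc(OCc2ccccc2)cc1 | starting material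
7 | Z-dibutylboron enolate of 5 | CCCCB(CCCC)O/C(=C\Oc1c(OC)cc(Br)cc1OC)N1[C@@H](Cc2ccccc2)COC1=O | intermediate
8 | (S)-4-benzyl-3-[(2S,3R)-3-[4-(benzyloxy)phenyl]-2-(4-bromo-2,6-dimethoxyphenoxy)-3-hydroxypropanoyl]oxazolidin-2-one | COc1cc(Br)cc(OC)c1O[C@H](C(=O)N1[C@@H](Cc2ccccc2)COC1=O)[C@H](O)c1ccc(OCc2ccccc2)cc1 | intermediate
9 | (1R,2R)-1-[4-(benzyloxy)phenyl]-2-(4-bromo-2,6-dimethoxyphenoxy)propane-1,3-diol | COc1cc(Br)cc(OC)c1O[C@H](CO)[C@H](O)c1ccc(OCc2ccccc2)cc1 | intermediate
10 | 2-{[(1R,2R)-1-[4-(benzyloxy)phenyl]-1,3-bis(tert-butyldimethylsilyloxy)propan-2-yl]oxy}-5-bromo-1,3-dimethoxybenzene | COc1cc(Br)cc(OC)c1O[C@H](CO[Si](C)(C)C(C)(C)C)[C@H](O[Si](C)(C)C(C)(C)C)c1ccc(OCc2ccccc2)cc1 | intermediate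
11 | aryllithium from 10 (lithium in place of bromine) | COc1cc([Li])cc(OC)c1O[C@H](CO[Si](C)(C)C(C)(C)C)[C@H](O[Si](C)(C)C(C)(C)C)c1ccc(OCc2ccccc2)cc1 | intermediate
12 | 4-{[(1R,2R)-1-[4-(benzyloxy)phenyl]-1,3-bis(tert-butyldimethylsilyloxy)propan-2-yl]oxy}-3,5-dimethoxybenzaldehyde | COc1cc(C=O)cc(OC)c1O[C@H](CO[Si](C)(C)C(C)(C)C)[C@H](O[Si](C)(C)C(C)(C)C)c1ccc(OCc2ccccc2)cc1 | intermediate
13 | (S)-4-(4-{[(1R,2R)-1-[4-(benzyloxy)phenyl]-1,3-bis(tert-butyldimethylsilyloxy)propan-2-yl]oxy}-3,5-dimethoxyphenyl)oxetan-2-one | COc1cc([C@@H]2CC(=O)O2)cc(OC)c1O[C@H](CO[Si](C)(C)C(C)(C)C)[C@H](O[Si](C)(C)C(C)(C)C)c1ccc(OCc2ccccc2)cc1 | intermediate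
14 | 5-fluorobenzene-1,3-diol | Oc1cc(O)cc(F)c1 | starting material
15 | 1,3-bis(benzyloxy)-5-fluorobenzene | Fc1cc(OCc2ccccc2)cc(OCc2ccccc2)c1 | intermediate
16 | 1,5-bis(benzyloxy)-2-bromo-3-fluorobenzene | Fc1cc(OCc2ccccc2)cc(OCc2ccccc2)c1Br | intermediate
17 | [2,4-bis(benzyloxy)-6-fluorophenyl]lithium | [Li]c1c(F)cc(OCc2ccccc2)cc1OCc1ccccc1 | intermediate
18 | lithium (1S)-3-[2,4-bis(benzyloxy)-6-fluorophenyl]-1-(4-{[(1R,2R)-1-[4-(benzyloxy)phenyl]-1,3-bis(tert-butyldimethylsilyloxy)propan-2-yl]oxy}-3,5-dimethoxyphenyl)-3-oxopropan-1-olate | COc1cc([C@@H](O[Li])CC(=O)c2c(F)cc(OCc3ccccc3)cc2OCc2ccccc2)cc(OC)c1O[C@H](CO[Si](C)(C)C(C)(C)C)[C@H](O[Si](C)(C)C(C)(C)C)c1ccc(OCc2ccccc2)cc1 | intermediate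
19 | (2S)-5,7-bis(benzyloxy)-2-(4-{[(1R,2R)-1-[4-(benzyloxy)phenyl]-1,3-bis(tert-butyldimethylsilyloxy)propan-2-yl]oxy}-3,5-dimethoxyphenyl)chroman-4-one | COc1cc([C@@H]2CC(=O)c3c(OCc4ccccc4)cc(OCc4ccccc4)cc3O2)cc(OC)c1O[C@H](CO[Si](C)(C)C(C)(C)C)[C@H](O[Si](C)(C)C(C)(C)C)c1ccc(OCc2ccccc2)cc1 | intermediate
20 | (2S)-5,7-bis(benzyloxy)-2-(4-{[(1R,2R)-1-[4-(benzyloxy)phenyl]-1,3-dihydroxypropan-2-yl]oxy}-3,5-dimethoxyphenyl)chroman-4-one | COc1cc([C@@H]2CC(=O)c3c(OCc4ccccc4)cc(OCc4ccccc4)cc3O2)cc(OC)c1O[C@H](CO)[C@H](O)c1ccc(OCc2ccccc2)cc1 | intermediate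
21 | (2S)-5,7-dihydroxy-2-(4-{[(1R,2R)-1,3-dihydroxy-1-(4-hydroxyphenyl)propan-2-yl]oxy}-3,5-dimethoxyphenyl)chroman-4-one | COc1cc([C@@H]2CC(=O)c3c(O)cc(O)cc3O2)cc(OC)c1O[C@H](CO)[C@H](O)c1ccc(O)cc1 | target

**Step count and risks**

Total steps: 12. Longest linear sequence: 10 (steps 1–7, then 10–12); steps 8–9 form the ring A branch.

Steps most likely to fail:

1. Step 10 (proposed new method). What may go wrong:
   - deprotonation of the lactone at C3 instead of carbonyl addition;
   - a second addition of the aryllithium to the new ketone;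
   - loss of LiF from the aryllithium to an aryne on warming;
   - SNAr on the electron-rich ring A so slow that retro-aldol cleavage of the keto-alkoxide erodes the configuration at C2.

   Fallback with known chemistry, which drops the lactone and sets C2 by asymmetric conjugate addition: it sets out from aryl bromide 10. Bromine–lithium exchange to aryllithium 11, B(OiPr)3 and dilute HCl give 4-{[(1R,2R)-1-[4-(benzyloxy)phenyl]-1,3-bis(tert-butyldimethylsilyloxy)propan-2-yl]oxy}-3,5-dimethoxyphenylboronic acid F1. Commercial 5,7-dihydroxychromen-4-one is benzylated (BnBr, K2CO3, DMF, 60 °C) to 5,7-bis(benzyloxy)chromen-4-one F2. Asymmetric conjugate addition of F1 to F2 (Pd(OCOCF3)2, the t-BuPyOx antipode that gives the 2S product, NH4PF6, H2O, ClCH2CH2Cl, 60 °C) should give the protected flavanone directly, and the route is rejoined at compound 19.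

2. Step 7. What may go wrong: low conversion of a fairly unreactive aromatic aldehyde, insufficient facial selectivity, or loss of the 4-aryl lactone by decarboxylation on purification.

   Fallback by reduction instead of cycloaddition: it sets out from aldehyde 12. Homologation with ethyl diazoacetate (NbCl5, CH2Cl2) gives ethyl 3-(4-{[(1R,2R)-1-[4-(benzyloxy)phenyl]-1,3-bis(tert-butyldimethylsilyloxy)propan-2-yl]oxy}-3,5-dimethoxyphenyl)-3-oxopropanoate F3. Asymmetric transfer hydrogenation (RuCl[(S,S)-TsDPEN](p-cymene), HCO2H/Et3N) gives the ethyl (3S)-3-hydroxy ester F4. Saponification (LiOH, THF/H2O) gives the (3S)-3-hydroxy acid F5. Lactonisation by carboxyl activation (PhSO2Cl, pyridine, 0 °C), which does not touch the carbinol centre, returns to the route at compound 13.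

3. Step 12. What may go wrong: over-reduction, that is hydrogenolysis of the free benzylic C–OH bond of the side chain or reductive opening of ring C at C2–O1, before all three benzyl ethers are gone.

   Fallback by reversing the deprotection order, so that the silyl ether shields the benzylic C–O bond during hydrogenolysis: it sets out from compound 19. Hydrogenolysis (H2, Pd/C, EtOAc) gives (2S)-5,7-dihydroxy-2-(4-{[(1R,2R)-1,3-bis(tert-butyldimethylsilyloxy)-1-(4-hydroxyphenyl)propan-2-yl]oxy}-3,5-dimethoxyphenyl)chroman-4-one F6. HF·pyridine in THF/pyridine then removes both silyl groups and the route is rejoined at compound 21.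

**Further compounds**

F1 | step 10 | 4-{[(1R,2R)-1-[4-(benzyloxy)phenyl]-1,3-bis(tert-butyldimethylsilyloxy)propan-2-yl]oxy}-3,5-dimethoxyphenylboronic acid | COc1cc(B(O)O)cc(OC)c1O[C@H](CO[Si](C)(C)C(C)(C)C)[C@H](O[Si](C)(C)C(C)(C)C)c1ccc(OCc2ccccc2)cc1
F2 | step 10 | 5,7-bis(benzyloxy)chromen-4-one | O=c1ccoc2cc(OCc3ccccc3)cc(OCc3ccccc3)c12
F3 | step 7 | ethyl 3-(4-{[(1R,2R)-1-[4-(benzyloxy)phenyl]-1,3-bis(tert-butyldimethylsilyloxy)propan-2-yl]oxy}-3,5-dimethoxyphenyl)-3-oxopropanoate | COc1cc(C(=O)CC(=O)OCC)cc(OC)c1O[C@H](CO[Si](C)(C)C(C)(C)C)[C@H](O[Si](C)(C)C(C)(C)C)c1ccc(OCc2ccccc2)cc1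
F4 | step 7 | ethyl (3S)-3-(4-{[(1R,2R)-1-[4-(benzyloxy)phenyl]-1,3-bis(tert-butyldimethylsilyloxy)propan-2-yl]oxy}-3,5-dimethoxyphenyl)-3-hydroxypropanoate | COc1cc([C@@H](O)CC(=O)OCC)cc(OC)c1O[C@H](CO[Si](C)(C)C(C)(C)C)[C@H](O[Si](C)(C)C(C)(C)C)c1ccc(OCc2ccccc2)cc1
F5 | step 7 | (3S)-3-(4-{[(1R,2R)-1-[4-(benzyloxy)phenyl]-1,3-bis(tert-butyldimethylsilyloxy)propan-2-yl]oxy}-3,5-dimethoxyphenyl)-3-hydroxypropanoic acid | COc1cc([C@@H](O)CC(=O)O)cc(OC)c1O[C@H](CO[Si](C)(C)C(C)(C)C)[C@H](O[Si](C)(C)C(C)(C)C)c1ccc(OCc2ccccc2)cc1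
F6 | step 12 | (2S)-5,7-dihydroxy-2-(4-{[(1R,2R)-1,3-bis(tert-butyldimethylsilyloxy)-1-(4-hydroxyphenyl)propan-2-yl]oxy}-3,5-dimethoxyphenyl)chroman-4-one | COc1cc([C@@H]2CC(=O)c3c(O)cc(O)cc3O2)cc(OC)c1O[C@H](CO[Si](C)(C)C(C)(C)C)[C@H](O[Si](C)(C)C(C)(C)C)c1ccc(O)cc1
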